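**Strategy**

The key step exploits the cyclopentane ring, numbered C1 (aryl/methyl quaternary carbon), C2 (CHMe), C3 (bromomethylidene carbon), C4 and C5: with C3 as a latent ketone, C1–C2–C3–C4–C5 is a pentadienyl unit, so the ring is disconnected at C1–C5 to a cross-conjugated dienone. One enantioselective, silicon-directed Nazarov cyclisation closes the five-membered ring, creates the quaternary stereocentre C1, fixes the alkene at C4=C5 and sets C2 on protonation. Its precursor is a single (E,E)-dienone with the aryl/methyl tetrasubstituted alkene on one side and a β-trimethylsilylvinyl group on the other, assembled by stereoretentive cross-coupling so that no alkene isomers reach the key step.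

Key step: step 5

Remark on the chemistry: which antipode of the acid catalyst favours the required conrotation cannot be assigned in advance; the one that leads to the (4R) series is used. In the commentary, C1–C5 always mean the ring atoms of the target as numbered above; compound names use their own locants.

**Route**

Step 1
Reactants: 1 methyl 2-methyl-3-oxobutanoate
Product: 2 methyl (2E)-2-methyl-3-{[(4-methylphenyl)sulfonyl]oxy}but-2-enoate (tosyloxy group trans to the ester)
Conditions: TsCl, Me2N(CH2)6NMe2, MeCN, 0 °C to rt
Reagents that add atoms: p-toluenesulfonyl chloride, Cc1ccc(cc1)S(=O)(=O)Cl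
Why: Sulfonylation of the β-keto ester under lithium-free amine conditions is a known stereocomplementary enol tosylation in which the non-chelated enolate is trapped with the tosyloxy group trans to the ester, so the E isomer should result and fix the alkene geometry for everything that follows.

Step 2
Reactants: 2 methyl (2E)-2-methyl-3-{[(4-methylphenyl)sulfonyl]oxy}but-2-enoate, 3 (2-methoxy-4-methylphenyl)boronic acid
Product: 4 methyl (2E)-3-(2-methoxy-4-methylphenyl)-2-methylbut-2-enoate (aryl trans to the ester, cis to the α-methyl group)
Conditions: Pd(OAc)2 (cat.), SPhos, K3PO4, toluene/H2O, 80 °C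
Reagents that add atoms: none
Why: Suzuki–Miyaura coupling of a β-tosyloxy acrylate (oxidative addition into the activated C–O bond, transmetalation, reductive elimination) is stereoretentive, so the aryl group should take the place of the tosyloxy group, trans to the ester and cis to the α-methyl group.

Step 3
Reactants: 4 methyl (2E)-3-(2-methoxy-4-methylphenyl)-2-methylbut-2-enoate
Product: 5 (2E)-N-methoxy-3-(2-methoxy-4-methylphenyl)-N,2-dimethylbut-2-enamide
Conditions: MeNH(OMe)·HCl, i-PrMgCl, THF, −20 °C to rt
Reagents that add atoms: N,O-dimethylhydroxylamine hydrochloride, CNOC.Cl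
Why: Weinreb amide formation by attack of the chloromagnesium amide of N,O-dimethylhydroxylamine on the methyl ester is a standard acyl substitution that should leave the tetrasubstituted alkene and its geometry untouched.

Step 4
Reactants: 5 (2E)-N-methoxy-3-(2-methoxy-4-methylphenyl)-N,2-dimethylbut-2-enamide, 6 (E)-(2-bromoethenyl)trimethylsilane
Product: 9 (1E,4E)-5-(2-methoxy-4-methylphenyl)-4-methyl-1-(trimethylsilyl)hexa-1,4-dien-3-one, via vinyllithium 7 (not isolated), via lithium hemiaminal alkoxide 8 (not isolated)
Conditions: 6, t-BuLi (2 equiv), Et2O, −78 °C; then 5, THF, −78 to 0 °C; aq NH4Cl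
Reagents that add atoms: none
Why: Bromine–lithium exchange with two equivalents of t-BuLi retains the E geometry of the vinyl unit, and the Weinreb ketone synthesis stops at the chelated tetrahedral adduct 8 until the quench, so a single addition should give the cross-conjugated dienone.

Step 5
Reactants: 9 (1E,4E)-5-(2-methoxy-4-methylphenyl)-4-methyl-1-(trimethylsilyl)hexa-1,4-dien-3-one
Product: 11 (4R,5R)-4-(2-methoxy-4-methylphenyl)-4,5-dimethylcyclopent-2-en-1-one (C5 methyl cis to the aryl group), via dienol 10 (not isolated)
Conditions: IDPi (confined chiral imidodiphosphorimidate Brønsted acid, 5 mol %, the enantiomer that furnishes (3R)-10), PhOH (1.2 equiv), toluene, −20 °C to rt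
Reagents that add atoms: none
Why: Proposed new method: the confined acid protonates the carbonyl oxygen to give a hydroxypentadienyl cation paired with the chiral anion, a conrotatory 4π electrocyclisation joins C1 to C5 and thereby closes the only new ring, the five-membered carbocycle, the resulting β-silyl-stabilised oxyallyl cation hands its silyl group to phenol so that the alkene can only appear at C4=C5, and dienol 10 is protonated at C2. The closest known reaction types are the silicon-directed Nazarov cyclisation, which with achiral acids is known to close onto fully substituted termini, and the enantioselective Nazarov cyclisation of simple and of β-silyl divinyl ketones under chiral Brønsted acids; the new element is an aryl,methyl-disubstituted terminus that becomes a quaternary stereocentre under catalyst control. C1 is set by the catalyst, whose chiral pocket must favour one of the two conrotations, and this torquoselectivity maps onto one configuration only because the tetrasubstituted alkene enters as a single E isomer. C2 is set by the substrate, since the proton should reach the dienol on the face opposite the bulky aryl group and so leave the C2 methyl cis to it, and the low temperature and catalytic acid loading should not equilibrate this α′ centre afterwards. Regioselectivity of the alkene is secured by silicon, and reactivity by the α-methyl group, which favours the s-trans/s-trans conformer, and by the electron-rich aryl group, which stabilises the cation.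

Step 6
Reactants: 11 (4R,5R)-4-(2-methoxy-4-methylphenyl)-4,5-dimethylcyclopent-2-en-1-one
Product: 12 (2R,3R)-3-(2-methoxy-4-methylphenyl)-2,3-dimethylcyclopentan-1-one (C2 methyl cis to the aryl group)
Conditions: H2 (1 atm), Pd/C, EtOAc, rt
Reagents that add atoms: none
Why: Heterogeneous catalytic hydrogenation under neutral conditions should saturate the unhindered disubstituted C4=C5 enone bond selectively over the ketone and the arene, and it leaves C1 and C2 alone because C2 can only be lost through enolisation.

Step 7
Reactants: 12 (2R,3R)-3-(2-methoxy-4-methylphenyl)-2,3-dimethylcyclopentan-1-one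
Product: 13 1-[(1R,2R,3E)-3-(bromomethylidene)-1,2-dimethylcyclopentyl]-2-methoxy-4-methylbenzene (bromine anti to C2)
Conditions: (Ph3PCH2Br)Br, NaN(SiMe3)2, THF, −60 °C; then 12, −60 °C to rt
Reagents that add atoms: (bromomethyl)triphenylphosphonium bromide, BrC[P+](c1ccccc1)(c1ccccc1)c1ccccc1.[Br-]
Why: Wittig olefination with (bromomethylidene)triphenylphosphorane generated at low temperature is the established route from hindered α-branched cyclic ketones to E-bromomethylidene compounds, the bromine settling anti to the more substituted α-carbon C2, while any deprotonation by the ylide should occur at the unhindered C4 methylene and so spare the C2 configuration.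

Step 8
Reactants: 13 1-[(1R,2R,3E)-3-(bromomethylidene)-1,2-dimethylcyclopentyl]-2-methoxy-4-methylbenzene
Product: 14 1-bromo-5-[(1R,2R,3E)-3-(bromomethylidene)-1,2-dimethylcyclopentyl]-4-methoxy-2-methylbenzene (aryl bromine para to the methoxy group)
Conditions: NBS, MeCN, 0 °C to rt, dark
Reagents that add atoms: N-bromosuccinimide, O=C1CCC(=O)N1Br
Why: Electrophilic aromatic substitution with NBS in acetonitrile is para-selective for anisoles, and the position para to the methoxy group is further activated by the adjacent methyl group, whereas the bromine-substituted exocyclic alkene is too electron-poor to compete.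

Step 9
Reactants: 14 1-bromo-5-[(1R,2R,3E)-3-(bromomethylidene)-1,2-dimethylcyclopentyl]-4-methoxy-2-methylbenzene
Product: 16 4-bromo-2-[(1R,2R,3E)-3-(bromomethylidene)-1,2-dimethylcyclopentyl]-5-methylphenol, via aryloxydibromoborane 15 (not isolated)
Conditions: BBr3, CH2Cl2, −78 to 0 °C; then H2O
Reagents that add atoms: none
Why: Lewis acid mediated ether cleavage, in which BBr3 coordinates the ether oxygen and bromide removes the methyl group by SN2 attack, should free the phenol at low temperature without touching the aryl bromide, the vinyl bromide or either stereocentre, and hydrolysis of borane 15 on work-up gives the target.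

**Compound list**

1 | methyl 2-methyl-3-oxobutanoate | COC(=O)C(C)C(C)=O | starting material
2 | methyl (2E)-2-methyl-3-{[(4-methylphenyl)sulfonyl]oxy}but-2-enoate | COC(=O)/C(C)=C(C)/OS(=O)(=O)c1ccc(C)cc1 | intermediate
3 | (2-methoxy-4-methylphenyl)boronic acid | COc1cc(C)ccc1B(O)O | starting material
4 | methyl (2E)-3-(2-methoxy-4-methylphenyl)-2-methylbut-2-enoate | COc1cc(C)ccc1/C(C)=C(\C)C(=O)OC | intermediate
5 | (2E)-N-methoxy-3-(2-methoxy-4-methylphenyl)-N,2-dimethylbut-2-enamide | COc1cc(C)ccc1/C(C)=C(\C)C(=O)N(C)OC | intermediate
6 | (E)-(2-bromoethenyl)trimethylsilane | C[Si](C)(C)/C=C/Br | starting material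
7 | [(E)-2-(trimethylsilyl)ethenyl]lithium (formed in the flask) | C[Si](C)(C)/C=C/[Li] | intermediate
8 | lithium (1E,4E)-3-[methoxy(methyl)amino]-5-(2-methoxy-4-methylphenyl)-4-methyl-1-(trimethylsilyl)hexa-1,4-dien-3-olate (formed in the flask) | COc1cc(C)ccc1/C(C)=C(\C)C(O[Li])(/C=C/[Si](C)(C)C)N(C)OC | intermediate
9 | (1E,4E)-5-(2-methoxy-4-methylphenyl)-4-methyl-1-(trimethylsilyl)hexa-1,4-dien-3-one | COc1cc(C)ccc1/C(C)=C(\C)C(=O)/C=C/[Si](C)(C)C | intermediate
10 | (3R)-3-(2-methoxy-4-methylphenyl)-2,3-dimethylcyclopenta-1,4-dien-1-ol (formed in the flask) | COc1cc(C)ccc1[C@]1(C)C=CC(O)=C1C | intermediate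
11 | (4R,5R)-4-(2-methoxy-4-methylphenyl)-4,5-dimethylcyclopent-2-en-1-one | COc1cc(C)ccc1[C@]1(C)C=CC(=O)[C@@H]1C | intermediate
12 | (2R,3R)-3-(2-methoxy-4-methylphenyl)-2,3-dimethylcyclopentan-1-one | COc1cc(C)ccc1[C@]1(C)CCC(=O)[C@@H]1C | intermediate
13 | 1-[(1R,2R,3E)-3-(bromomethylidene)-1,2-dimethylcyclopentyl]-2-methoxy-4-methylbenzene | COc1cc(C)ccc1[C@]1(C)CC/C(=C\Br)[C@@H]1C | intermediate
14 | 1-bromo-5-[(1R,2R,3E)-3-(bromomethylidene)-1,2-dimethylcyclopentyl]-4-methoxy-2-methylbenzene | COc1cc(C)c(Br)cc1[C@]1(C)CC/C(=C\Br)[C@@H]1C | intermediate
15 | dibromo{4-bromo-2-[(1R,2R,3E)-3-(bromomethylidene)-1,2-dimethylcyclopentyl]-5-methylphenoxy}borane (formed in the flask) | Cc1cc(OB(Br)Br)c(cc1Br)[C@]1(C)CC/C(=C\Br)[C@@H]1C | intermediate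
16 | 4-bromo-2-[(1R,2R,3E)-3-(bromomethylidene)-1,2-dimethylcyclopentyl]-5-methylphenol | Cc1cc(O)c([C@]2(C)CC/C(=C\Br)[C@@H]2C)cc1Br | target

**Step count**

Total step count: 9. Longest linear sequence: 9 steps (1 to 16); 3 and 6 enter as side inputs.

**Steps most likely to fail**

Step 5 (key step). Ring closure at the fully substituted, aryl-stabilised terminus may be so slow that protodesilylation of the vinylsilane or geometric isomerisation of the tetrasubstituted alkene through the cation competes. The two conrotations may also be poorly differentiated, and protonation at C2 may be unselective. The fallback uses known chemistry and sets out from 9. The classical achiral silicon-directed Nazarov cyclisation with stoichiometric FeCl3 (CH2Cl2, −30 to 0 °C) should give the enone as the racemate, that is 11 together with its mirror image (4S,5S)-4-(2-methoxy-4-methylphenyl)-4,5-dimethylcyclopent-2-en-1-one F1. Preparative chromatography on a chiral stationary phase separates the two and rejoins the route at 11. If the C2 methyl has not come out cis to the aryl group, the (4R) material is converged, C2 being the only enolisable position of the enone. LiN(i-Pr)2 (THF, −78 °C) gives lithium (3R)-3-(2-methoxy-4-methylphenyl)-2,3-dimethylcyclopenta-1,4-dien-1-olate F2, and quenching with 2,6-di-tert-butyl-4-methylphenol at −78 °C should deliver the proton to the face opposite the aryl group, again giving 11.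

Step 7. The thermally fragile bromo ylide may decompose, or merely enolise the hindered cyclopentanone, faster than it adds. Conversion then stalls, the E/Z ratio erodes, and any enolisation towards C2 would scramble that centre. The fallback sets out from 12. A boron-Wittig olefination with LiCH(Bpin)2 (from CH2(Bpin)2 and lithium 2,2,6,6-tetramethylpiperidide, THF, −78 °C to rt) uses a thermally robust carbanion that adds to the carbonyl group at −78 °C and eliminates with boron anti to the bulkier α-carbon. It should give 2-{(E)-[(2S,3R)-3-(2-methoxy-4-methylphenyl)-2,3-dimethylcyclopentylidene]methyl}-4,4,5,5-tetramethyl-1,3,2-dioxaborolane F3. Copper-mediated bromodeboronation (CuBr2, MeOH/H2O, 70 °C), which retains the alkene geometry, then comes back to the route at 13. Any concurrent para-bromination of the anisole ring would only anticipate step 8.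

Step 4. Addition of the vinyllithium to the twisted, doubly flanked amide carbonyl group may be slower than deprotonation of the allylic methyl groups or base-induced fragmentation of the N-methoxy group, so that the amide is consumed unproductively. The fallback sets out from 5. Reduction with i-Bu2AlH (THF, −78 °C) should stop at (2E)-3-(2-methoxy-4-methylphenyl)-2-methylbut-2-enal F4. This far more electrophilic aldehyde takes up vinyllithium 7 at −78 °C to give (1E,4E)-5-(2-methoxy-4-methylphenyl)-4-methyl-1-(trimethylsilyl)hexa-1,4-dien-3-ol F5 (carbinol centre unimportant). Oxidation of the bis-allylic alcohol with MnO2 (CH2Cl2, rt) comes back to the route at 9.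

**Further compounds**

F1 | step 5 | (4S,5S)-4-(2-methoxy-4-methylphenyl)-4,5-dimethylcyclopent-2-en-1-one | COc1cc(C)ccc1[C@@]1(C)C=CC(=O)[C@H]1C
F2 | step 5 | lithium (3R)-3-(2-methoxy-4-methylphenyl)-2,3-dimethylcyclopenta-1,4-dien-1-olate | COc1cc(C)ccc1[C@]1(C)C=CC(O[Li])=C1C
F3 | step 7 | 2-{(E)-[(2S,3R)-3-(2-methoxy-4-methylphenyl)-2,3-dimethylcyclopentylidene]methyl}-4,4,5,5-tetramethyl-1,3,2-dioxaborolane | COc1cc(C)ccc1[C@]1(C)CC/C(=C\B2OC(C)(C)C(C)(C)O2)[C@@H]1C
F4 | step 4 | (2E)-3-(2-methoxy-4-methylphenyl)-2-methylbut-2-enal | COc1cc(C)ccc1/C(C)=C(\C)C=O
F5 | step 4 | (1E,4E)-5-(2-methoxy-4-methylphenyl)-4-methyl-1-(trimethylsilyl)hexa-1,4-dien-3-ol | COc1cc(C)ccc1/C(C)=C(\C)C(O)/C=C/[Si](C)(C)C
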